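**Strategy.** The route rests on cutting ring B at C7–C8 and C9–C10: a Diels–Alder addition of methyl but-2-ynoate to a bicyclic dienyl enol lactone in which the C4 carboxyl carbon (C18) is tied to O-6. The lactone locks the hindered C10=C5–C6=C7 diene s-cis and turns the 4-methyl group into an angular substituent, so the one stereocentre set by catalysis (C4) dictates the quaternary C10; the adduct already holds O-6, C11 and a C8=C9 alkene, from which C5, C6, C8 and C9 follow by substrate control. The feature exploited is the γ-hydroxy acid C18–C4–C5–C6–O spanning the peri positions of rings A and B.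

Key step: step 6

Numbering: labdane-type locants are used for the core (decalin C1–C10; C11 on C9; C18 = 4α-carboxyl carbon; side chain C11–C16, C16 being the lactone CH–O).
Assumption: the 6α-hydroxy-18-oic acid motif (13 onwards) is handled as the open hydroxy acid, as in the target, and should not lactonise under the neutral or basic conditions used.

**Decalin fragment**

Step 1
Reactants: 1 tert-butyl 2-oxocyclohexane-1-carboxylate
Product: 2 tert-butyl (1R)-1-methyl-2-oxocyclohexane-1-carboxylate
Conditions: MeI, chiral N-spiro binaphthyl ammonium bromide phase-transfer catalyst (1 mol%, antipode that delivers R), CsOH·H2O, toluene, −40 °C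
Reagents that add atoms: iodomethane, CI
Why: Asymmetric phase-transfer alkylation, in which the chiral ammonium enolate ion pair is C-methylated on one face and so sets C4, the only core stereocentre that is not relayed.

Step 2
Reactants: 2 tert-butyl (1R)-1-methyl-2-oxocyclohexane-1-carboxylate
Product: 3 tert-butyl (1R)-1,3-dimethyl-2-oxocyclohexane-1-carboxylate (C3 epimers)
Conditions: LDA, THF, −78 °C; MeI, −78 to 0 °C
Reagents that add atoms: iodomethane, CI
Why: Kinetic enolate alkylation at the only enolisable α-carbon (future C10); the new centre is of no consequence because it becomes sp2 in step 3.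

Step 3
Reactants: 3 tert-butyl (1R)-1,3-dimethyl-2-oxocyclohexane-1-carboxylate
Product: 4 tert-butyl (1R)-1,3-dimethyl-2-(trifluoromethylsulfonyloxy)cyclohex-2-ene-1-carboxylate
Conditions: KHMDS, THF, −78 to 0 °C; PhNTf2, −78 °C to rt
Reagents that add atoms: N-phenylbis(trifluoromethanesulfonimide), O=S(=O)(N(c1ccccc1)S(=O)(=O)C(F)(F)F)C(F)(F)F
Why: Enol triflate formation from the potassium enolate, which can only form towards the methyl-bearing carbon because C4 is quaternary, as with 2,2,6-trimethylcyclohexanone.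

Step 4
Reactants: 4 tert-butyl (1R)-1,3-dimethyl-2-(trifluoromethylsulfonyloxy)cyclohex-2-ene-1-carboxylate
Product: 6 tert-butyl (1R)-2-ethynyl-1,3-dimethylcyclohex-2-ene-1-carboxylate, via TMS-enyne 5 (not isolated)
Conditions: TMS-acetylene, Pd(PPh3)4 (5 mol%), CuI, i-Pr2NH, DMF, 50 °C; then K2CO3, MeOH, rt
Reagents that add atoms: ethynyltrimethylsilane, C#C[Si](C)(C)C
Why: Sonogashira coupling of the vinyl triflate followed by protodesilylation in the same pot, as practised on 2,6,6-trimethylcyclohexenyl triflate.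

Step 5
Reactants: 6 tert-butyl (1R)-2-ethynyl-1,3-dimethylcyclohex-2-ene-1-carboxylate
Product: 8 (7aR)-4,7a-dimethyl-3-methylidene-5,6,7,7a-tetrahydro-2-benzofuran-1(3H)-one, via alkynoic acid 7 (not isolated)
Conditions: TFA/CH2Cl2 (1:4), 0 °C to rt; evaporate; then AuCl (5 mol%), K2CO3 (10 mol%), MeCN, rt
Reagents that add atoms: none
Why: Acidolysis of the tert-butyl ester and gold-catalysed 5-exo-dig cycloisomerisation of the γ-alkynoic acid should give the methylidene enol lactone without touching C4.

Step 6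
Reactants: 8 (7aR)-4,7a-dimethyl-3-methylidene-5,6,7,7a-tetrahydro-2-benzofuran-1(3H)-one; 9 methyl but-2-ynoate
Product: 10 methyl (2aR,5aS)-2a,5a,7-trimethyl-2-oxo-2a,3,4,5,5a,8-hexahydro-2H-naphtho[1,8-bc]furan-6-carboxylate (18,6-enol lactone of the Δ5,Δ8-dien-11-oate)
Conditions: 9 (3 equiv), toluene, BHT (cat.), 130 °C, sealed tube
Reagents that add atoms: none
Why: Thermal normal-electron-demand Diels–Alder reaction, concerted but asynchronous, with bonding from the nucleophilic methylidene carbon C7 to the β-carbon of the ynoate (C8) running ahead of C10–C9; the closest known reactions are the cycloadditions of 1-vinyl-2,6,6-trimethylcyclohexene and of 2-acyloxy-1,3-dienes with acetylenic esters. Ring B is closed by the suprafacial [4+2] mode across the diene termini C7 and C10, and no endo/exo question arises because the dienophile is an alkyne. The only new stereocentre, quaternary C10, is controlled by C4: the five-membered lactone holds C18 close to the diene plane and the 4-methyl group perpendicular to it as an angular substituent, so the alkyne should add to the opposite (α) face and the 10-methyl group should end up syn to the 4-methyl group. The step needs regioselectivity, which the 2-acyloxy group and the dialkylated terminus secure by raising the HOMO coefficient at C7 and which sterics reinforce by pairing the hindered C10 with the ester-bearing sp carbon. It also needs reactivity, which the lactone ring secures by locking the otherwise twisted tetrasubstituted diene s-cis.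

Step 7
Reactants: 10 Diels–Alder adduct
Product: 11 (1R,4aS,8aR)-5-(methoxycarbonyl)-1,4a,6-trimethyl-8-oxo-1,2,3,4,4a,7,8,8a-octahydronaphthalene-1-carboxylic acid (6-oxo-Δ8-en-11-oate-18-oic acid)
Conditions: 1 M aq. HCl/THF (1:3), 40 °C
Reagents that add atoms: water, O
Why: Acid-catalysed enol ester hydrolysis (C-protonation at C5, then collapse of the acyloxycarbenium ion) should release the C6 ketone and the C18 acid, with C5 protonated on the α face and, being α to the ketone, settling as the trans-fused 5α-H epimer.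

Step 8
Reactants: 11 keto acid
Product: 12 (1R,4aS,5S,6R,8aR)-5,6-epoxy-5-(methoxycarbonyl)-1,4a,6-trimethyl-8-oxodecahydronaphthalene-1-carboxylic acid (8α,9α-epoxide)
Conditions: DMDO (acetone solution, 3 equiv), CH2Cl2, 0 °C to rt
Reagents that add atoms: dimethyldioxirane, CC1(C)OO1
Why: Dioxirane epoxidation of the tetrasubstituted enoate under neutral conditions (no Baeyer–Villiger reaction, no enolisation) should occur on the α face, anti to the axial 10-methyl group, as epoxidations of drim-8-enes do.

Step 9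
Reactants: 12 epoxy keto acid
Product: 13 (1R,4aS,5R,6R,8S,8aR)-6,8-dihydroxy-5-(methoxycarbonyl)-1,4a,6-trimethyldecahydronaphthalene-1-carboxylic acid (6α,8α-diol, 9α-H)
Conditions: Li (8 equiv), NH3(l)/THF, −78 °C, 20 min; NH4Cl (s); work-up at pH 5, 0 °C
Reagents that add atoms: none
Why: Dissolving-metal reduction should do two known things at once: the hindered 6-ketone gives the thermodynamically preferred equatorial 6α-alcohol (as 11-oxo steroids give 11α-ols), and the α,β-epoxy ester is cleaved at C9–O to the 8α-alkoxide and an ester enolate that is protonated on quench from the less hindered α face (9α-H), the carboxylate staying inert.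

Step 10
Reactants: 13 dihydroxy ester acid
Product: 14 (1R,4aS,5R,6R,8S,8aR)-5-(methoxycarbonyl)-1,4a,6-trimethyl-6,8-bis(triethylsilyloxy)decahydronaphthalene-1-carboxylic acid
Conditions: TESOTf (3.5 equiv), 2,6-lutidine, CH2Cl2, −78 to 0 °C; then K2CO3, MeOH/H2O, 0 °C (cleaves the silyl ester only)
Reagents that add atoms: triethylsilyl trifluoromethanesulfonate, CC[Si](CC)(CC)OS(=O)(=O)C(F)(F)F
Why: Silylation with the silyl triflate should protect both the secondary and the tertiary alcohol (the latter to prevent retro-aldol cleavage or elimination at the β-oxy aldehyde stage), while the labile silyl ester at C18 is removed on mild basic work-up.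

Step 11
Reactants: 14 bis(silyl ether) ester acid
Product: 16 (1R,4aS,5R,6R,8S,8aR)-5-ethenyl-1,4a,6-trimethyl-6,8-bis(triethylsilyloxy)decahydronaphthalene-1-carboxylic acid, via aldehyde 15 (not isolated)
Conditions: DIBAL-H (3.2 equiv), CH2Cl2, −78 °C; then Ph3P=CH2 (from Ph3PCH3Br and KHMDS, 6 equiv), THF, −78 °C to rt
Reagents that add atoms: methyltriphenylphosphonium bromide, C[P+](c1ccccc1)(c1ccccc1)c1ccccc1.[Br-]
Why: Low-temperature DIBAL-H reduction should stop at the aluminium hemiacetal of the hindered ester (the acid being held as its aluminium carboxylate), and Wittig methylenation of the aldehyde released in situ gives the 9-vinyl group with C9 unchanged.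

**Butenolide fragment**

Step 12
Reactants: 17 methyl (2R)-oxirane-2-carboxylate
Product: 18 methyl (2R)-2-hydroxyhex-4-ynoate
Conditions: 1-propynyllithium (1.3 equiv), BF3·OEt2 (1.3 equiv), THF, −78 °C
Reagents that add atoms: 1-propynyllithium, [Li]C#CC
Why: BF3-mediated alkynylation of the epoxide at its unsubstituted carbon leaves the bought C2 stereocentre (future C16) untouched.

Step 13
Reactants: 18 methyl (2R)-2-hydroxyhex-4-ynoate
Product: 19 methyl (2R)-2-(tert-butyldimethylsilyloxy)hex-4-ynoate
Conditions: TBSCl, imidazole, DMF, rt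
Reagents that add atoms: tert-butyldimethylsilyl chloride, CC(C)(C)[Si](C)(C)Cl
Why: Standard silyl protection, which also prevents alkoxide-directed hydrozirconation in step 14.

Step 14
Reactants: 19 silyl ether alkyne
Product: 20 methyl (2R,4E)-2-(tert-butyldimethylsilyloxy)-5-iodohex-4-enoate
Conditions: Cp2Zr(H)Cl (2.2 equiv), THF, rt to 40 °C; then I2, 0 °C
Reagents that add atoms: iodine, II
Why: Hydrozirconation–iodination, in which syn addition of Zr–H places zirconium on the less hindered methyl-bearing alkyne carbon and iodinolysis with retention gives the (E)-2-iodoalkene.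

Step 15
Reactants: 20 iodoalkenyl ester
Product: 22 (3R,5E)-3-(tert-butyldimethylsilyloxy)-6-iodohept-5-en-2-one, via N-methoxy-N-methylamide 21 (not isolated)
Conditions: MeNHOMe·HCl (1.5 equiv), i-PrMgCl (3 equiv), THF, −20 °C; then MeMgBr (2 equiv), −20 to 0 °C
Reagents that add atoms: methylmagnesium bromide, C[Mg]Br
Why: In situ conversion of the ester into the N-methoxy-N-methylamide by the magnesium amide, then Grignard addition through the stable chelate, should give the methyl ketone without over-addition and without touching the alkenyl iodide.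

Step 16
Reactants: 22 silyloxy ketone
Product: 23 (3R,5E)-3-hydroxy-6-iodohept-5-en-2-one
Conditions: HF·pyridine, THF, 0 °C to rt
Reagents that add atoms: none
Why: Fluoride desilylation under mildly acidic conditions, which avoid base-induced epimerisation of the α-hydroxy ketone.

Step 17
Reactants: 23 α-hydroxy ketone
Product: 24 (5R)-5-[(2E)-3-iodobut-2-en-1-yl]-4-methylfuran-2(5H)-one
Conditions: Ph3P=C=C=O (1.2 equiv), toluene, 100 °C
Reagents that add atoms: (triphenylphosphoranylidene)ketene, O=C=C=P(c1ccccc1)(c1ccccc1)c1ccccc1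
Why: The ketenylidene ylide is acylated by the alcohol and the resulting ester ylide closes by intramolecular Wittig reaction on the ketone to the 4-methylbutenolide, with no bond change at C16.

**Union and end game**

Step 18
Reactants: 16 9-vinyl decalin acid; 24 iodoalkenyl butenolide
Product: 26 6,8-bis(triethylsilyl) ether of the target, via alkylborane 25 (not isolated)
Conditions: 9-BBN dimer (1.5 equiv, excess to cover the acid), THF, 0 °C to rt; then 24, PdCl2(dppf) (10 mol%), AsPh3, 3 M aq. K3PO4, DMF, rt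
Reagents that add atoms: none
Why: Anti-Markovnikov hydroboration of the monosubstituted alkene and B-alkyl Suzuki–Miyaura coupling with the alkenyl iodide, with retention of the (E) geometry, join C12 to C13 under mild aqueous base at room temperature, which the butenolide stereocentre should survive.

Step 19
Reactants: 26 bis(silyl ether)
Product: 27 target, (1R,4aS,5R,6R,8S,8aR)-6,8-dihydroxy-1,4a,6-trimethyl-5-{(3E)-3-methyl-5-[(2R)-3-methyl-5-oxo-2,5-dihydrofuran-2-yl]pent-3-en-1-yl}decahydronaphthalene-1-carboxylic acid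
Conditions: HF·pyridine, pyridine/THF, 0 °C to rt
Reagents that add atoms: none
Why: Fluoride desilylation under mildly acidic conditions should free both alcohols while leaving the butenolide, the tertiary alcohol and the trisubstituted alkene intact.

**Compound list**

1 | tert-butyl 2-oxocyclohexane-1-carboxylate | O=C1CCCCC1C(=O)OC(C)(C)C | starting material
2 | tert-butyl (1R)-1-methyl-2-oxocyclohexane-1-carboxylate | C[C@@]1(C(=O)OC(C)(C)C)CCCCC1=O | intermediate
3 | tert-butyl (1R)-1,3-dimethyl-2-oxocyclohexane-1-carboxylate (C3 epimers) | C[C@@]1(C(=O)OC(C)(C)C)CCCC(C)C1=O | intermediate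
4 | tert-butyl (1R)-1,3-dimethyl-2-(trifluoromethylsulfonyloxy)cyclohex-2-ene-1-carboxylate | C[C@@]1(C(=O)OC(C)(C)C)CCCC(C)=C1OS(=O)(=O)C(F)(F)F | intermediate
5 | tert-butyl (1R)-1,3-dimethyl-2-[(trimethylsilyl)ethynyl]cyclohex-2-ene-1-carboxylate | C[C@@]1(C(=O)OC(C)(C)C)CCCC(C)=C1C#C[Si](C)(C)C | intermediate
6 | tert-butyl (1R)-2-ethynyl-1,3-dimethylcyclohex-2-ene-1-carboxylate | C[C@@]1(C(=O)OC(C)(C)C)CCCC(C)=C1C#C | intermediate
7 | (1R)-2-ethynyl-1,3-dimethylcyclohex-2-ene-1-carboxylic acid | C[C@@]1(C(=O)O)CCCC(C)=C1C#C | intermediate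
8 | (7aR)-4,7a-dimethyl-3-methylidene-5,6,7,7a-tetrahydro-2-benzofuran-1(3H)-one | C[C@@]12CCCC(C)=C1C(=C)OC2=O | intermediate
9 | methyl but-2-ynoate | CC#CC(=O)OC | starting material
10 | methyl (2aR,5aS)-2a,5a,7-trimethyl-2-oxo-2a,3,4,5,5a,8-hexahydro-2H-naphtho[1,8-bc]furan-6-carboxylate | C[C@@]12CCC[C@]3(C)C(C(=O)OC)=C(C)CC(=C13)OC2=O | intermediate
11 | (1R,4aS,8aR)-5-(methoxycarbonyl)-1,4a,6-trimethyl-8-oxo-1,2,3,4,4a,7,8,8a-octahydronaphthalene-1-carboxylic acid | C[C@@]1(C(=O)O)CCC[C@]2(C)C(C(=O)OC)=C(C)CC(=O)[C@@H]12 | intermediate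
12 | (1R,4aS,5S,6R,8aR)-5,6-epoxy-5-(methoxycarbonyl)-1,4a,6-trimethyl-8-oxodecahydronaphthalene-1-carboxylic acid | C[C@@]1(C(=O)O)CCC[C@]2(C)[C@]3(C(=O)OC)O[C@]3(C)CC(=O)[C@@H]12 | intermediate
13 | (1R,4aS,5R,6R,8S,8aR)-6,8-dihydroxy-5-(methoxycarbonyl)-1,4a,6-trimethyldecahydronaphthalene-1-carboxylic acid | COC(=O)[C@@H]1[C@@]2(C)CCC[C@@](C)(C(=O)O)[C@@H]2[C@@H](O)C[C@@]1(C)O | intermediate
14 | (1R,4aS,5R,6R,8S,8aR)-5-(methoxycarbonyl)-1,4a,6-trimethyl-6,8-bis(triethylsilyloxy)decahydronaphthalene-1-carboxylic acid | COC(=O)[C@@H]1[C@@]2(C)CCC[C@@](C)(C(=O)O)[C@@H]2[C@@H](O[Si](CC)(CC)CC)C[C@@]1(C)O[Si](CC)(CC)CC | intermediate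
15 | (1R,4aS,5R,6R,8S,8aR)-5-formyl-1,4a,6-trimethyl-6,8-bis(triethylsilyloxy)decahydronaphthalene-1-carboxylic acid | O=C[C@@H]1[C@@]2(C)CCC[C@@](C)(C(=O)O)[C@@H]2[C@@H](O[Si](CC)(CC)CC)C[C@@]1(C)O[Si](CC)(CC)CC | intermediate
16 | (1R,4aS,5R,6R,8S,8aR)-5-ethenyl-1,4a,6-trimethyl-6,8-bis(triethylsilyloxy)decahydronaphthalene-1-carboxylic acid | C=C[C@@H]1[C@@]2(C)CCC[C@@](C)(C(=O)O)[C@@H]2[C@@H](O[Si](CC)(CC)CC)C[C@@]1(C)O[Si](CC)(CC)CC | intermediate
17 | methyl (2R)-oxirane-2-carboxylate | COC(=O)[C@H]1CO1 | starting material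
18 | methyl (2R)-2-hydroxyhex-4-ynoate | COC(=O)[C@H](O)CC#CC | intermediate
19 | methyl (2R)-2-(tert-butyldimethylsilyloxy)hex-4-ynoate | COC(=O)[C@H](O[Si](C)(C)C(C)(C)C)CC#CC | intermediate
20 | methyl (2R,4E)-2-(tert-butyldimethylsilyloxy)-5-iodohex-4-enoate | COC(=O)[C@H](O[Si](C)(C)C(C)(C)C)C/C=C(\C)I | intermediate
21 | (2R,4E)-2-(tert-butyldimethylsilyloxy)-5-iodo-N-methoxy-N-methylhex-4-enamide | CON(C)C(=O)[C@H](O[Si](C)(C)C(C)(C)C)C/C=C(\C)I | intermediate
22 | (3R,5E)-3-(tert-butyldimethylsilyloxy)-6-iodohept-5-en-2-one | CC(=O)[C@H](O[Si](C)(C)C(C)(C)C)C/C=C(\C)I | intermediate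
23 | (3R,5E)-3-hydroxy-6-iodohept-5-en-2-one | CC(=O)[C@H](O)C/C=C(\C)I | intermediate
24 | (5R)-5-[(2E)-3-iodobut-2-en-1-yl]-4-methylfuran-2(5H)-one | CC1=CC(=O)O[C@@H]1C/C=C(\C)I | intermediate
25 | B-alkyl-9-borabicyclo[3.3.1]nonane from 16 (boron on C12) | C1CCC2CCCC1B2CC[C@@H]1[C@@]2(C)CCC[C@@](C)(C(=O)O)[C@@H]2[C@@H](O[Si](CC)(CC)CC)C[C@@]1(C)O[Si](CC)(CC)CC | intermediate
26 | 6,8-bis(triethylsilyl) ether of the target | CC1=CC(=O)O[C@@H]1C/C=C(\C)CC[C@@H]1[C@@]2(C)CCC[C@@](C)(C(=O)O)[C@@H]2[C@@H](O[Si](CC)(CC)CC)C[C@@]1(C)O[Si](CC)(CC)CC | intermediate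
27 | (1R,4aS,5R,6R,8S,8aR)-6,8-dihydroxy-1,4a,6-trimethyl-5-{(3E)-3-methyl-5-[(2R)-3-methyl-5-oxo-2,5-dihydrofuran-2-yl]pent-3-en-1-yl}decahydronaphthalene-1-carboxylic acid | CC1=CC(=O)O[C@@H]1C/C=C(\C)CC[C@@H]1[C@@]2(C)CCC[C@@](C)(C(=O)O)[C@@H]2[C@@H](O)C[C@@]1(C)O | target

**Count.** Total steps: 19. Longest linear sequence: 13 (steps 1–11, 18, 19); the butenolide fragment takes 6 steps (12–17).

**Steps most likely to fail**

Step 6. The cycloaddition may be too slow at a tolerable temperature, so that the diene lactone oligomerises, or regiocontrol may erode. The fallback sets out from 8 and uses a more electrophilic dienophile under Lewis acid catalysis: but-2-ynal with Me2AlCl in CH2Cl2 at −78 to −40 °C should give (2aR,5aS)-2a,5a,7-trimethyl-2-oxo-2a,3,4,5,5a,8-hexahydro-2H-naphtho[1,8-bc]furan-6-carbaldehyde F1. Pinnick oxidation (NaClO2, NaH2PO4, 2-methylbut-2-ene) would then give the corresponding 6-carboxylic acid F2, and methylation with TMSCHN2 returns to 10.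

Step 9. The ester may be reduced or ammonolysed before the epoxide is cleaved, or equilibration at C6 may be incomplete. The fallback sets out from 12 and separates the two events: SmI2 in THF/MeOH at −78 °C should cleave only the α,β-epoxy ester to (1R,4aS,5R,6R,8aR)-6-hydroxy-5-(methoxycarbonyl)-1,4a,6-trimethyl-8-oxodecahydronaphthalene-1-carboxylic acid F3. The ketone is then reduced under thermodynamic control by reversible transfer hydrogenation (hydroxycyclopentadienyl ruthenium hydride catalyst, i-PrOH, 80 °C), which returns to 13.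

Step 1. Enantiofacial discrimination may be insufficient with the small electrophile iodomethane. The fallback sets out from 1 and buys the chirality instead: condensation with tert-butyl L-valinate (cat. TsOH, toluene, −H2O) should give the enamino ester tert-butyl (2S)-2-{[2-(tert-butoxycarbonyl)cyclohex-1-en-1-yl]amino}-3-methylbutanoate F4. Lithiation with LDA and methylation, under the solvent and additive regime that gives the (R) series, would give the imine tert-butyl (2S)-2-{[(2R)-2-(tert-butoxycarbonyl)-2-methylcyclohexylidene]amino}-3-methylbutanoate F5, and mild aqueous acid hydrolysis returns to 2 with release of the auxiliary.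

Further compounds
F1 | step 6 | (2aR,5aS)-2a,5a,7-trimethyl-2-oxo-2a,3,4,5,5a,8-hexahydro-2H-naphtho[1,8-bc]furan-6-carbaldehyde | C[C@@]12CCC[C@]3(C)C(C=O)=C(C)CC(=C13)OC2=O
F2 | step 6 | (2aR,5aS)-2a,5a,7-trimethyl-2-oxo-2a,3,4,5,5a,8-hexahydro-2H-naphtho[1,8-bc]furan-6-carboxylic acid | C[C@@]12CCC[C@]3(C)C(C(=O)O)=C(C)CC(=C13)OC2=O
F3 | step 9 | (1R,4aS,5R,6R,8aR)-6-hydroxy-5-(methoxycarbonyl)-1,4a,6-trimethyl-8-oxodecahydronaphthalene-1-carboxylic acid | COC(=O)[C@@H]1[C@@]2(C)CCC[C@@](C)(C(=O)O)[C@@H]2C(=O)C[C@@]1(C)O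
F4 | step 1 | tert-butyl (2S)-2-{[2-(tert-butoxycarbonyl)cyclohex-1-en-1-yl]amino}-3-methylbutanoate | CC(C)[C@H](NC1=C(C(=O)OC(C)(C)C)CCCC1)C(=O)OC(C)(C)C
F5 | step 1 | tert-butyl (2S)-2-{[(2R)-2-(tert-butoxycarbonyl)-2-methylcyclohexylidene]amino}-3-methylbutanoate | CC(C)[C@H](N=C1CCCC[C@@]1(C)C(=O)OC(C)(C)C)C(=O)OC(C)(C)C
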